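**Retrosynthetic overview**
1. Numbering: ring A = C1(H)Me–C2–C3–C4(H)Br–C5Me2–C6 (spiro). Ring B = C6–C7–C8–C9(Me)Cl–C10(H)Br–C11. The strategy rests on one feature. C6 is stereogenic only because C10, not C8, carries bromine, and C9 lies para to C6 and bears a heteroatom. With C9 as C=O and both arms unsaturated, ring B is a cyclohexa-2,5-dienone, that is, a dearomatised para-alkylphenol whose C6 is only prochiral.
2. Late disconnections (editing of ring B): C9–Cl ⇒ C9–OH (retention); C10–Br ⇒ C9–C10 epoxide (SN2); epoxide ⇒ C9(Me)=C10 alkene ⇒ C9 enol triflate ⇒ C10=C11 enone. C4–Br ⇒ 4S alcohol (SN2 inversion).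
3. C6 ⇒ spirodienone: an ene-reductase saturates only the C7=C8 arm.
4. Key disconnection C5–C6: ipso (para) attack of an aryl silyl ether on the tertiary carbon of a side-chain (S)-epoxide, which closes ring A.
5. Ring order: ring B first (Michael/aldol annulation of (S)-citronellal with methyl vinyl ketone, then aromatisation), ring A second (step 7). After that ring B is only edited.

Key step: step 7

Remark: locants in all names are those of the overview. The enzyme of step 8 is defined by its function (the panel member that reduces the C7=C8 arm), not by a strain name. Oxone is entered as its active salt KHSO5.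

**Step 1**
Reactants: 1 (S)-citronellal; 2 methyl vinyl ketone
Product: 4 (3S)-3,7-dimethyl-2-(3-oxobutyl)oct-6-enal (both C2 epimers), via diethyl enamine of citronellal 3 (not isolated)
Conditions: Et2NSiMe3 (20 mol %), MeCN, reflux; aq. NH4Cl
Reagents that add atoms: none
Why: Stork-type enamine Michael addition run catalytically in amine: enamine 3 adds through the aldehyde α-carbon (future C6) to the enone terminus (future C7) and hydrolysis frees the amine again; C1 is β to the carbonyl and untouched, and the new C6 centre is left unassigned because step 4 erases it.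

**Step 2**
Reactants: 4 (3S)-3,7-dimethyl-2-(3-oxobutyl)oct-6-enal
Product: 6 4-[(2S)-6-methylhept-5-en-2-yl]cyclohex-2-en-1-one (both ring epimers), via ring ketol 5 (not isolated)
Conditions: aq. KOH, n-Bu4NOH (cat.), THF–Et2O, reflux
Reagents that add atoms: none
Why: Intramolecular aldol condensation (second half of a Robinson-type annulation): the methyl ketone enolate carbon (C10) closes on the aldehyde carbon (C11) to ketol 5, and E1cB loss of water gives the C10=C11 enone of ring B.

**Step 3**
Reactants: 6 4-[(2S)-6-methylhept-5-en-2-yl]cyclohex-2-en-1-one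
Product: 8 trimethyl({4-[(2S)-6-methylhept-5-en-2-yl]cyclohexa-1,5-dien-1-yl}oxy)silane, via lithium dienolate 7 (not isolated)
Conditions: LDA, THF, −78 °C; TMSCl, −78 → 0 °C
Reagents that add atoms: chlorotrimethylsilane, C[Si](C)(C)Cl
Why: Kinetic deprotonation of a cyclohexenone removes the α′ proton (C8), and O-silylation of the cross-conjugated dienolate 7 fixes this regiochemistry for the dehydrogenation.

**Step 4**
Reactants: 8 trimethylsilyl dienol ether
Product: 10 4-[(2S)-6-methylhept-5-en-2-yl]phenol, via 4-H cyclohexadienone 9 (not isolated)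
Conditions: Pd(OAc)2 (1.05 equiv), MeCN, rt
Reagents that add atoms: none
Why: Saegusa–Ito oxidation: palladation at C8 and β-hydride loss from C7 give dienone 9, which tautomerises at once to the phenol and erases C6 without involving the benzylic C1–H; the selenium/peroxide alternative is avoided because it would endanger the side-chain alkene.

**Step 5**
Reactants: 10 4-[(2S)-6-methylhept-5-en-2-yl]phenol
Product: 11 tert-butyl(dimethyl){4-[(2S)-6-methylhept-5-en-2-yl]phenoxy}silane
Conditions: TBSCl, imidazole, DMF, rt
Reagents that add atoms: tert-butyldimethylsilyl chloride, CC(C)(C)[Si](C)(C)Cl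
Why: Standard imidazole-promoted O-silylation; the silyl ether keeps oxygen a strong para donor, should survive the cold basic epoxidation medium, and is an easily lost group on oxygen in step 7.

**Step 6**
Reactants: 11 aryl TBS ether
Product: 12 tert-butyl(dimethyl)(4-{(2S)-4-[(2S)-3,3-dimethyloxiran-2-yl]butan-2-yl}phenoxy)silane
Conditions: ent-Shi ketone (L-fructose-derived, 30 mol %), Oxone, K2CO3, Na2B4O7/Na2EDTA buffer, n-Bu4NHSO4, MeCN–CH2(OMe)2, 0 °C
Reagents that add atoms: potassium peroxymonosulfate (Oxone), [K+].[O-]S(=O)(=O)OO
Why: Shi asymmetric epoxidation (chiral dioxirane, spiro transition state) of the only alkene; the D-fructose ketone gives R epoxides from Me2C=CH–CH2R alkenes, so its enantiomer is used to set S at the secondary epoxide carbon (future C4), and the remote C1 centre plays no part.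

**Step 7**
Reactants: 12 epoxy aryl TBS ether
Product: 15 (1S,4S)-4-hydroxy-1,5,5-trimethylspiro[5.5]undeca-7,10-dien-9-one, via spiro silyloxocarbenium aluminate 13 (not isolated), via dimethylaluminium alkoxide 14 (not isolated)
Conditions: Me2AlCl (1.2 equiv), CH2Cl2, −78 °C; Et3N, then aq. Rochelle salt
Reagents that add atoms: none
Why: Proposed new method: Me2AlCl binds the epoxide oxygen, the tertiary C5–O bond stretches, and C6, the arene carbon para to the silyloxy group, attacks C5 from the rear to give the spiro silyloxocarbenium (arenium) zwitterion 13, whose silyl group is taken by chloride to leave the aluminium alkoxide 14 of the dienone (protonated on work-up). The closest known reaction types are Lewis-acid epoxide-initiated cation-π cyclisations onto arenes and polyenes and the intramolecular ipso (para) alkylative dearomatisation of phenols and para-oxygenated arenes to spiro[5.5]cyclohexa-2,5-dienones, which have not been combined on a trisubstituted epoxide. Ring A closes 6-endo with respect to the epoxide (C4 and C5 both become ring members, oxygen stays on C4) and spiro (ipso) at the arene, through a chair that keeps the C1 methyl and the C4–O bond equatorial. No stereocentre is made at C5 or at C6 (two identical enone arms); C4 retains the untouched C–O bond of the (S)-epoxide and so emerges 4S, trans to the C1 methyl brought by citronellal. The step needs ipso rather than ortho attack and opening at C5 rather than C4: C6 is the ring carbon most activated by the para oxygen and the only one that reaches C5 through a six-membered ring (the ortho carbons are meta to oxygen and would need a seven-membered ring at C5 or substitution at secondary C4), and only tertiary C5 can carry the developing charge, which also disfavours 5-exo ipso closure at C4. A chloride-bearing, proton-scavenging Lewis acid at −78 °C should make loss of silicon faster than 1,2-migration in 13 (dienone–phenol pathway) and than Meinwald-type isomerisation of the epoxide.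

**Step 8**
Reactants: 15 spirodienone
Product: 16 (1S,4S,6R)-4-hydroxy-1,5,5-trimethylspiro[5.5]undec-10-en-9-one
Conditions: ene-reductase (Old Yellow Enzyme family, panel hit), NADP+ (cat.), glucose dehydrogenase, D-glucose, KPi buffer pH 7, DMSO (5 % v/v), 30 °C
Reagents that add atoms: none
Why: Known ene-reductase desymmetrisation of 4,4-disubstituted cyclohexa-2,5-dienones (flavin hydride to Cβ = C7, protein proton to Cα = C8) applied to a spirocyclic member of the class: the two arms of 15 are diastereotopic, an enzyme selected for the C7=C8 arm (equatorial on the ring-A chair, on the side of the C4 hydroxyl and away from the C1 methyl) makes C6 R, and the resulting 4,4-disubstituted enone is a much poorer substrate, so reduction should stop there.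

**Step 9**
Reactants: 16 hydroxy spiro-enone
Product: 18 (1S,4R,6R)-4-bromo-1,5,5-trimethylspiro[5.5]undec-10-en-9-one, via alkoxyphosphonium bromide 17 (not isolated)
Conditions: CBr4, P(n-Oct)3 (added last, slowly), toluene, 70 °C
Reagents that add atoms: carbon tetrabromide, BrC(Br)(Br)Br
Why: Appel reaction of the kind used for neopentylic secondary alcohols in bromoterpenoid synthesis: bromide displaces the phosphine oxide from 17 by SN2 with inversion (4S alcohol to 4R bromide, now cis to the C1 methyl); the non-polar acid-free medium holds back E2 loss and Wagner–Meerwein shift, slow addition keeps free phosphine away from the hindered enone, ring B carries no sensitive halide yet, and the product can relax by ring-A inversion to the chair with equatorial bromine.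

**Step 10**
Reactants: 18 bromo spiro-enone
Product: 20 (1S,4R,6S)-4-bromo-1,5,5-trimethylspiro[5.5]undec-9-en-9-yl trifluoromethanesulfonate, via lithium enolate 19 (not isolated)
Conditions: L-Selectride, THF, −78 °C; PhNTf2, −78 °C → rt
Reagents that add atoms: N-phenylbis(trifluoromethanesulfonimide), O=S(=O)(N(c1ccccc1)S(=O)(=O)C(F)(F)F)C(F)(F)F
Why: Conjugate reduction–triflation: the bulky borohydride adds 1,4 to the β-unsubstituted cyclohexenone (hydride to C11) and gives the regiodefined C9=C10 enolate 19, which the triflimide traps on oxygen; the neopentylic secondary bromide is inert at −78 °C, and C6 is untouched (its descriptor changes to S only through CIP ranking).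

**Step 11**
Reactants: 20 enol triflate
Product: 21 (1S,4R,6S)-4-bromo-1,5,5,9-tetramethylspiro[5.5]undec-9-ene
Conditions: Me2Zn, Pd(PPh3)4 (5 mol %), THF, 0 °C → rt
Reagents that add atoms: dimethylzinc, C[Zn]C
Why: Negishi methylation of an enol triflate: Pd(0) inserts into the C(sp2)–OTf bond far faster than into an unactivated hindered secondary C–Br bond, and the neutral organozinc avoids base-induced loss of HBr.

**Step 12**
Reactants: 21 bromo spiro-alkene
Product: 22 (1S,4R,6S,9S,10R)-4-bromo-9,10-epoxy-1,5,5,9-tetramethylspiro[5.5]undecane (oxygen on the ring-B face of C1, away from C5)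
Conditions: Shi ketone (D-fructose-derived, 30 mol %), Oxone, K2CO3, Na2B4O7/Na2EDTA buffer, n-Bu4NHSO4, MeCN–CH2(OMe)2, 0 °C
Reagents that add atoms: potassium peroxymonosulfate (Oxone), [K+].[O-]S(=O)(=O)OO
Why: Second Shi epoxidation: for a 1-methylcyclohexene-type alkene the D-fructose ketone delivers oxygen in the (9S,10R) sense, which here is the face of C1; reagent control is required because the C1 branch, axial on ring B, leans over this face.

**Step 13**
Reactants: 22 epoxide
Product: 24 (1S,4R,6S,9S,10S)-4,10-dibromo-1,5,5,9-tetramethylspiro[5.5]undecan-9-ol, via lithium alkoxide 23 (not isolated)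
Conditions: Li2NiBr4 (0.4 M in THF), 0 °C → rt; pH 7 phosphate buffer
Reagents that add atoms: dilithium tetrabromonickelate, [Li+].[Li+].[Ni+2].[Br-].[Br-].[Br-].[Br-]
Why: Epoxide opening by a soft, nearly neutral bromide source: SN2 attack at secondary C10 with inversion puts bromine on the face of C5 and leaves the C9–O bond untouched, since tertiary C9 is closed to SN2 and the medium is too weakly acidic to ionise it.

**Step 14**
Reactants: 24 trans bromohydrin
Product: 27 (1S,4R,6S,9S,10S)-4,10-dibromo-9-chloro-1,5,5,9-tetramethylspiro[5.5]undecane (CNP0396146.1), via C9 chlorosulfite 25 (not isolated), via bromonium chloride ion pair 26 (not isolated)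
Conditions: SOCl2, CH2Cl2, −20 → 0 °C, no base
Reagents that add atoms: thionyl chloride, ClS(Cl)=O
Why: Neighbouring-group (anchimeric) participation by bromine: chlorosulfite 25 ionises at tertiary C9, the trans C10 bromine bridges the face opposite the departing oxygen (ion 26), and chloride returns to C9, the carbon bearing the charge, from the side the oxygen left, which means overall retention and a trans Br/Cl pair, with no base present to promote elimination.

**Compound list**
1 | (S)-citronellal | C[C@H](CC=O)CCC=C(C)C | starting material
2 | methyl vinyl ketone | CC(=O)C=C | starting material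
3 | (E)-N,N-diethyl enamine of (S)-citronellal | C[C@H](/C=C/N(CC)CC)CCC=C(C)C | intermediate
4 | (3S)-3,7-dimethyl-2-(3-oxobutyl)oct-6-enal (both C2 epimers) | C[C@H](C(CCC(C)=O)C=O)CCC=C(C)C | intermediate
5 | 3-hydroxy-4-[(2S)-6-methylhept-5-en-2-yl]cyclohexan-1-one (ring ketol) | C[C@H](C1CCC(=O)CC1O)CCC=C(C)C | intermediate
6 | 4-[(2S)-6-methylhept-5-en-2-yl]cyclohex-2-en-1-one (both ring epimers) | C[C@H](C1CCC(=O)C=C1)CCC=C(C)C | intermediate
7 | lithium cross-conjugated dienolate of 6 | C[C@H](C1CC=C([O-])C=C1)CCC=C(C)C.[Li+] | intermediate
8 | trimethyl({4-[(2S)-6-methylhept-5-en-2-yl]cyclohexa-1,5-dien-1-yl}oxy)silane | C[C@H](C1CC=C(O[Si](C)(C)C)C=C1)CCC=C(C)C | intermediate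
9 | 4-[(2S)-6-methylhept-5-en-2-yl]cyclohexa-2,5-dien-1-one | C[C@H](C1C=CC(=O)C=C1)CCC=C(C)C | intermediate
10 | 4-[(2S)-6-methylhept-5-en-2-yl]phenol | C[C@H](c1ccc(O)cc1)CCC=C(C)C | intermediate
11 | tert-butyl(dimethyl){4-[(2S)-6-methylhept-5-en-2-yl]phenoxy}silane | C[C@H](c1ccc(O[Si](C)(C)C(C)(C)C)cc1)CCC=C(C)C | intermediate
12 | tert-butyl(dimethyl)(4-{(2S)-4-[(2S)-3,3-dimethyloxiran-2-yl]butan-2-yl}phenoxy)silane | C[C@H](c1ccc(O[Si](C)(C)C(C)(C)C)cc1)CC[C@@H]1OC1(C)C | intermediate
13 | spiro silyloxocarbenium (arenium) ion with C4 chlorodimethylaluminate (zwitterion) | C[C@H]1CC[C@H](O[Al-](C)(C)Cl)C(C)(C)C12C=CC(=[O+][Si](C)(C)C(C)(C)C)C=C2 | intermediate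
14 | dimethylaluminium C4 alkoxide of the spirodienone | C[C@H]1CC[C@H](O[Al](C)C)C(C)(C)C12C=CC(=O)C=C2 | intermediate
15 | (1S,4S)-4-hydroxy-1,5,5-trimethylspiro[5.5]undeca-7,10-dien-9-one | C[C@H]1CC[C@H](O)C(C)(C)C12C=CC(=O)C=C2 | intermediate
16 | (1S,4S,6R)-4-hydroxy-1,5,5-trimethylspiro[5.5]undec-10-en-9-one | C[C@H]1CC[C@H](O)C(C)(C)[C@]12CCC(=O)C=C2 | intermediate
17 | C4 alkoxy(tri-n-octyl)phosphonium bromide of 16 | C[C@H]1CC[C@H](O[P+](CCCCCCCC)(CCCCCCCC)CCCCCCCC)C(C)(C)[C@]12CCC(=O)C=C2.[Br-] | intermediate
18 | (1S,4R,6R)-4-bromo-1,5,5-trimethylspiro[5.5]undec-10-en-9-one | C[C@H]1CC[C@@H](Br)C(C)(C)[C@]12CCC(=O)C=C2 | intermediate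
19 | lithium C9=C10 enolate | C[C@H]1CC[C@@H](Br)C(C)(C)[C@]12CCC([O-])=CC2.[Li+] | intermediate
20 | (1S,4R,6S)-4-bromo-1,5,5-trimethylspiro[5.5]undec-9-en-9-yl triflate | C[C@H]1CC[C@@H](Br)C(C)(C)[C@]12CCC(OS(=O)(=O)C(F)(F)F)=CC2 | intermediate
21 | (1S,4R,6S)-4-bromo-1,5,5,9-tetramethylspiro[5.5]undec-9-ene | C[C@H]1CC[C@@H](Br)C(C)(C)[C@]12CCC(C)=CC2 | intermediate
22 | (1S,4R,6S,9S,10R)-4-bromo-9,10-epoxy-1,5,5,9-tetramethylspiro[5.5]undecane | C[C@H]1CC[C@@H](Br)C(C)(C)[C@]12CC[C@]3(C)O[C@@H]3C2 | intermediate
23 | lithium C9 alkoxide of 24 | C[C@H]1CC[C@@H](Br)C(C)(C)[C@]12CC[C@](C)([O-])[C@@H](Br)C2.[Li+] | intermediate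
24 | (1S,4R,6S,9S,10S)-4,10-dibromo-1,5,5,9-tetramethylspiro[5.5]undecan-9-ol | C[C@H]1CC[C@@H](Br)C(C)(C)[C@]12CC[C@](C)(O)[C@@H](Br)C2 | intermediate
25 | C9 chlorosulfite of 24 | C[C@H]1CC[C@@H](Br)C(C)(C)[C@]12CC[C@](C)(OS(=O)Cl)[C@@H](Br)C2 | intermediate
26 | C9–C10 bromonium ion (bromine on the face of C5), chloride ion pair | C[C@H]1CC[C@@H](Br)C(C)(C)[C@]12CC[C@@]3(C)[Br+][C@H]3C2.[Cl-] | intermediate
27 | (1S,4R,6S,9S,10S)-4,10-dibromo-9-chloro-1,5,5,9-tetramethylspiro[5.5]undecane (CNP0396146.1) | C[C@H]1CC[C@@H](Br)C(C)(C)[C@]12CC[C@](C)(Cl)[C@@H](Br)C2 | target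

**Total step count:** 14. **Longest linear sequence:** 14 steps (from 1).

**Steps most likely to fail**

Step 7 (Proposed new method).
- What may go wrong: two fully substituted carbons must be joined at the price of aromaticity. The activated epoxide may isomerise by hydride shift or close at C4 before C6 attacks. The arenium ion may also rearomatise by 1,2-shift before it loses silicon.
- Fallback, known chemistry only: the aromaticity penalty is removed by using a silyl dienol ether as the terminating nucleophile.
- It sets out from enone 6. ent-Shi epoxidation touches only the electron-rich side-chain alkene and gives epoxy enone F1.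
- Thermodynamic γ-deprotonation (KOt-Bu, THF) followed by TBSCl gives the extended silyl dienol ether F2, which contains C9(OSi)=C10–C11=C6.
- MeAlCl2 in CH2Cl2 at −78 °C then starts an epoxide-initiated cation–olefin cyclisation terminated by a silyl enol ether. Here it runs through the γ-carbon C6 (vinylogous Mukaiyama-type alkylation) and gives spiro hydroxy enone F3 as either or both C6 epimers.
- DDQ in dioxane dehydrogenates C7–C8 and erases C6, so the route is rejoined at 15.

Step 8.
- What may go wrong: the β-carbons of 15 flank a spiro centre that sits between a quaternary and a tertiary carbon. Binding over the flavin may fail altogether, or active enzymes may reduce the other arm or both arms.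
- Fallback: catalyst control is replaced by substrate control with separation and recycling.
- It sets out from 15. L-Selectride (2 equiv, the first consumed by the hydroxyl) in THF at −78 °C adds hydride only once, because the cross-conjugated dienolate formed is inert to more hydride. It is expected to prefer the exposed equatorial C7=C8 arm.
- The two possible products are diastereomers and are separated by chromatography. The C6 epimer F4 is returned to 15 with DDQ and resubmitted. The route is rejoined at 16.

Step 13.
- What may go wrong: ring B is strongly biased towards the chair that keeps quaternary C5 equatorial and C1 axial, because an axial C5 would have to turn one of its three carbon substituents into ring B.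
- In that chair the diaxial (Fürst–Plattner) mode of opening of 22 leads to C9, and attack at C10 must pass through a twist-boat. The opening may therefore be very slow or turn to the tertiary carbon.
- The same bias leaves bromine and hydroxyl of 24 diequatorial, which weakens bromine participation in step 14.
- Fallback: the diaxial mode is used instead of opposed.
- It sets out from 22. Aqueous 48 % HBr in CHCl3 at 0 °C opens the epoxide at C9, where Markovnikov and diaxial preferences agree. This gives the diaxial bromohydrin F5, with the tertiary C9 bromide on the face of C5 and the C10 hydroxyl on the face of C1.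
- SOCl2 without base gives its C10 chlorosulfite F6, whose leaving group is antiperiplanar to bromine. As oxygen leaves, bromine swings from C9 towards C10 and gives the same bridged ion 26.
- Chloride opens 26 at the charge-bearing tertiary C9. The route is rejoined at 26 and ends at 27, bypassing steps 13 and 14.

**Further compounds**
F1 | step 7 | 4-{(2S)-4-[(2S)-3,3-dimethyloxiran-2-yl]butan-2-yl}cyclohex-2-en-1-one (both ring epimers) | C[C@H](C1CCC(=O)C=C1)CC[C@@H]1OC1(C)C
F2 | step 7 | tert-butyl(dimethyl)silyl extended dienol ether (4-substituted 1-silyloxycyclohexa-1,3-diene) of F1 | C[C@H](C1=CC=C(O[Si](C)(C)C(C)(C)C)CC1)CC[C@@H]1OC1(C)C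
F3 | step 7 | (1S,4S)-4-hydroxy-1,5,5-trimethylspiro[5.5]undec-10-en-9-one (C6 unassigned, either or both epimers) | C[C@H]1CC[C@H](O)C(C)(C)C12CCC(=O)C=C2
F4 | step 8 | (1S,4S,6S)-4-hydroxy-1,5,5-trimethylspiro[5.5]undec-10-en-9-one (C6 epimer of 16) | C[C@H]1CC[C@H](O)C(C)(C)[C@@]12CCC(=O)C=C2
F5 | step 13 | (1S,4R,6S,9R,10R)-4,9-dibromo-1,5,5,9-tetramethylspiro[5.5]undecan-10-ol | C[C@H]1CC[C@@H](Br)C(C)(C)[C@]12CC[C@@](C)(Br)[C@H](O)C2
F6 | step 13 | C10 chlorosulfite of F5 | C[C@H]1CC[C@@H](Br)C(C)(C)[C@]12CC[C@@](C)(Br)[C@H](OS(=O)Cl)C2
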